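**Plan**

- Retrosynthesis: the phenols are masked as silyl ethers, and ethanol is added back across the furan (ethoxy on C5, hydrogen on C2) to give a 2-ethoxy-2,5-dihydrofuran. Its C3=C4 double bond is then cut by ring-closing metathesis to an acyclic diene acetal.
- The diene acetal is cut at the acetal C–O bond into a racemic aryl vinyl carbinol and the diethyl acetal of an (S)-2-substituted acrolein. That acetal is cut at the ester C–O bond and at the carbinol–vinyl C–C bond (2-lithioacrolein acetal plus 4-methylpent-3-enal).
- Forward: the chain is joined C–C first, then ester, then mixed acetal. The only new ring, the furan, is closed as its dihydro acetal by metathesis, aromatized by loss of ethanol, and desilylated last.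
- Enabling feature: the furan carries hydrogen on C3 and C5, the aryl group on C2 and the side chain on C4. C3=C4 can therefore be the olefin made from a vinyl group and a 1,1-disubstituted olefin, C5 (aldehyde oxidation level) can be the acetal carbon whose ethoxy group leaves, and C2 holds the proton that is lost.
- Stereochemistry: the single (S) centre comes from a Sharpless kinetic resolution of the allylic alcohol (D-(−)-DIPT leaves the (S)-enantiomer) and is only O-acylated afterwards. The two extra centres of the acetal are uncontrolled and vanish on aromatization.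

Key step: step 8

Remark: the aryl vinyl carbinol is used as the racemate and the acetal carbon forms without control, so the diene acetal and the dihydrofuran are carried as diastereomer mixtures that share the (S) carbinol centre.

**Step 1**
Reactants: 1 4-methylpent-3-en-1-ol
Product: 2 4-methylpent-3-enal
Conditions: Dess–Martin periodinane (1.2 equiv), NaHCO3, CH2Cl2, 0 °C to rt; filtered, dried and used at once as a solution
Reagents that add atoms: none
Why: Dess–Martin oxidation under bicarbonate buffering should take the primary alcohol to the aldehyde without the acid or base that would move the trisubstituted double bond into conjugation, and immediate use avoids loss of the volatile, labile aldehyde.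

**Step 2**
Reactants: 3 2-bromo-3,3-diethoxyprop-1-ene; 2 4-methylpent-3-enal
Product: 5 rac-2-(diethoxymethyl)-6-methylhepta-1,5-dien-3-ol, via 2-lithio-3,3-diethoxyprop-1-ene 4 (not isolated)
Conditions: n-BuLi (1.05 equiv), THF, −78 °C; then 2, −78 °C; aq. NH4Cl
Reagents that add atoms: none
Why: Bromine–lithium exchange at the sp2 carbon is fast at −78 °C, and the resulting 2-lithioacrolein acetal (an acrolein α-anion equivalent) should undergo 1,2-addition to the aldehyde to give the racemic allylic alcohol, with no stereocontrol sought at this stage.

**Step 3**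
Reactants: 5 rac-2-(diethoxymethyl)-6-methylhepta-1,5-dien-3-ol
Product: 6 (3S)-2-(diethoxymethyl)-6-methylhepta-1,5-dien-3-ol
Conditions: Ti(OiPr)4 (0.2 equiv), D-(−)-diisopropyl tartrate (0.25 equiv), t-BuOOH (0.6 equiv), 4 Å molecular sieves, CH2Cl2, −20 °C, stopped just past half conversion; aq. NaOH/brine work-up
Reagents that add atoms: none
Why: Sharpless kinetic resolution: with the D-(−)-tartrate the titanium–tartrate–hydroperoxide complex should epoxidize the allylic 1,1-disubstituted olefin of the (R)-enantiomer much faster, so the (S)-alcohol is left behind and sets the only stereocentre of the target, while the merely homoallylic trisubstituted olefin reacts far more slowly.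

**Step 4**
Reactants: 6 (3S)-2-(diethoxymethyl)-6-methylhepta-1,5-dien-3-ol; 7 3-methylbut-2-enoic acid
Product: 8 (3S)-2-(diethoxymethyl)-6-methylhepta-1,5-dien-3-yl 3-methylbut-2-enoate
Conditions: DCC, DMAP (cat.), CH2Cl2, 0 °C to rt
Reagents that add atoms: none
Why: Steglich esterification acylates at oxygen only, so the configuration at carbon is retained, and carbodiimide activation of the free acid avoids the acid chloride/amine conditions that favour deconjugation of the senecioyl unit through a vinylketene.

**Step 5**
Reactants: 9 2,5-dihydroxybenzaldehyde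
Product: 10 2,5-bis(tert-butyldimethylsilyloxy)benzaldehyde
Conditions: TBSCl (2.4 equiv), imidazole, DMF, rt
Reagents that add atoms: tert-butyldimethylsilyl chloride, CC(C)(C)[Si](C)(C)Cl
Why: Imidazole-mediated silylation of both phenols removes the acidic protons before the Grignard addition and installs groups that fluoride removes at the end without touching the ester or the furan.

**Step 6**
Reactants: 10 2,5-bis(tert-butyldimethylsilyloxy)benzaldehyde
Product: 11 rac-1-[2,5-bis(tert-butyldimethylsilyloxy)phenyl]prop-2-en-1-ol
Conditions: CH2=CHMgBr, THF, −78 °C; aq. NH4Cl at −78 °C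
Reagents that add atoms: vinylmagnesium bromide, C=C[Mg]Br
Why: Grignard 1,2-addition to the aryl aldehyde should give the racemic vinyl carbinol, with reaction and quench kept cold to suppress migration of the ortho silyl group to the new alkoxide; the new centre needs no control because it is destroyed in step 9.

**Step 7**
Reactants: 8 (3S)-2-(diethoxymethyl)-6-methylhepta-1,5-dien-3-yl 3-methylbut-2-enoate; 11 rac-1-[2,5-bis(tert-butyldimethylsilyloxy)phenyl]prop-2-en-1-ol
Product: 13 (3S)-2-[{1-[2,5-bis(tert-butyldimethylsilyloxy)phenyl]prop-2-enyloxy}(ethoxy)methyl]-6-methylhepta-1,5-dien-3-yl 3-methylbut-2-enoate (mixture at the acetal carbon and the benzylic carbon), via collidinium triflate salt 12 (not isolated)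
Conditions: TESOTf (1.1 equiv), 2,4,6-collidine (3 equiv), CH2Cl2, 0 °C; then 11 (2 equiv), 0 °C to rt
Reagents that add atoms: none
Why: Mixed-acetal formation through a pyridinium-type salt: the silyl triflate removes one ethoxy group as its silyl ether, collidine traps the oxocarbenium ion as an N,O-acetal salt, and the added alcohol should displace collidine at the acetal carbon under base-buffered conditions that spare the silyl ethers, the allylic ester and the ionizable benzylic alcohol.

**Step 8**
Reactants: 13 (3S)-2-[{1-[2,5-bis(tert-butyldimethylsilyloxy)phenyl]prop-2-enyloxy}(ethoxy)methyl]-6-methylhepta-1,5-dien-3-yl 3-methylbut-2-enoate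
Product: 14 (1S)-1-{5-[2,5-bis(tert-butyldimethylsilyloxy)phenyl]-2-ethoxy-2,5-dihydrofuran-3-yl}-4-methylpent-3-enyl 3-methylbut-2-enoate (mixture at ring C2 and C5)
Conditions: second-generation Grubbs catalyst RuCl2(=CHPh)(PCy3)(H2IMes) (5 mol %), CH2Cl2 (0.01 M), 40 °C; filtration through Et3N-deactivated silica
Reagents that add atoms: none
Why: Ring-closing olefin metathesis: the ruthenium benzylidene exchanges onto the monosubstituted vinyl group, the resulting alkylidene adds intramolecularly across the 1,1-disubstituted olefin to a ruthenacyclobutane, and cycloreversion releases the 2,5-dihydrofuran with a trisubstituted double bond while ethylene is expelled via the ruthenium methylidene. The closest known reaction type is the ring-closing metathesis of mixed allylic acetals to 2-alkoxy-2,5-dihydrofurans that are afterwards aromatized with acid. The single ring, five-membered, is closed at the later furan C3–C4 bond, the four other ring bonds being already present in the O–CH(OEt) tether. No stereocentre is formed, the (S)-carbinol centre is a spectator, and the acetal and benzylic ring carbons stay as mixtures because step 9 turns both into sp2 carbons. The step needs site selectivity among four olefins, and the substrate secures it: the vinyl group is the only monosubstituted olefin and therefore the loading site, the 1,1-disubstituted olefin is the only partner within reach of a five-membered closure, the prenyl olefin could close only an eight-membered ring, and the senecioyl olefin is trisubstituted and electron-poor. High dilution keeps dimerization through the vinyl group from competing.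

**Step 9**
Reactants: 14 (1S)-1-{5-[2,5-bis(tert-butyldimethylsilyloxy)phenyl]-2-ethoxy-2,5-dihydrofuran-3-yl}-4-methylpent-3-enyl 3-methylbut-2-enoate
Product: 15 (1S)-1-{5-[2,5-bis(tert-butyldimethylsilyloxy)phenyl]furan-3-yl}-4-methylpent-3-enyl 3-methylbut-2-enoate
Conditions: PPTS (10 mol %), CH2Cl2, rt
Reagents that add atoms: none
Why: Acid-catalysed elimination of ethanol: the mild acid ionizes the ethoxy group to an allyl-stabilized oxocarbenium ion, which should lose the proton on the aryl-bearing carbon to give the aromatic furan without any oxidant, and pyridinium tosylate is too weak to cleave the aryl silyl ethers or ionize the ester.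

**Step 10**
Reactants: 15 (1S)-1-{5-[2,5-bis(tert-butyldimethylsilyloxy)phenyl]furan-3-yl}-4-methylpent-3-enyl 3-methylbut-2-enoate
Product: 16 (1S)-1-[5-(2,5-dihydroxyphenyl)furan-3-yl]-4-methylpent-3-enyl 3-methylbut-2-enoate
Conditions: TBAF (2.2 equiv), AcOH (2.5 equiv), THF, 0 °C, under argon
Reagents that add atoms: none
Why: Fluoride-mediated desilylation of the two aryl silyl ethers, with acetic acid protonating the phenoxides as they form so that the ester is neither cleaved nor transferred, and with oxygen excluded so that the hydroquinone is not oxidized to the quinone.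

**Compound list**

1 | 4-methylpent-3-en-1-ol | CC(C)=CCCO | starting material
2 | 4-methylpent-3-enal | CC(C)=CCC=O | intermediate
3 | 2-bromo-3,3-diethoxyprop-1-ene | CCOC(OCC)C(Br)=C | starting material
4 | 2-lithio-3,3-diethoxyprop-1-ene | [Li]C(=C)C(OCC)OCC | intermediate
5 | rac-2-(diethoxymethyl)-6-methylhepta-1,5-dien-3-ol | CC(C)=CCC(O)C(=C)C(OCC)OCC | intermediate
6 | (3S)-2-(diethoxymethyl)-6-methylhepta-1,5-dien-3-ol | CC(C)=CC[C@H](O)C(=C)C(OCC)OCC | intermediate
7 | 3-methylbut-2-enoic acid | CC(C)=CC(=O)O | starting material
8 | (3S)-2-(diethoxymethyl)-6-methylhepta-1,5-dien-3-yl 3-methylbut-2-enoate | CC(C)=CC[C@H](OC(=O)C=C(C)C)C(=C)C(OCC)OCC | intermediate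
9 | 2,5-dihydroxybenzaldehyde | O=Cc1cc(O)ccc1O | starting material
10 | 2,5-bis(tert-butyldimethylsilyloxy)benzaldehyde | O=Cc1cc(O[Si](C)(C)C(C)(C)C)ccc1O[Si](C)(C)C(C)(C)C | intermediate
11 | rac-1-[2,5-bis(tert-butyldimethylsilyloxy)phenyl]prop-2-en-1-ol | C=CC(O)c1cc(O[Si](C)(C)C(C)(C)C)ccc1O[Si](C)(C)C(C)(C)C | intermediate
12 | 1-[(3S)-1-ethoxy-6-methyl-2-methylidene-3-(3-methylbut-2-enoyloxy)hept-5-en-1-yl]-2,4,6-trimethylpyridin-1-ium trifluoromethanesulfonate (mixture at the N,O-acetal carbon) | CC(C)=CC[C@H](OC(=O)C=C(C)C)C(=C)C(OCC)[n+]1c(C)cc(C)cc1C.[O-]S(=O)(=O)C(F)(F)F | intermediate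
13 | (3S)-2-[{1-[2,5-bis(tert-butyldimethylsilyloxy)phenyl]prop-2-enyloxy}(ethoxy)methyl]-6-methylhepta-1,5-dien-3-yl 3-methylbut-2-enoate (mixture at the acetal and benzylic carbons) | CC(C)=CC[C@H](OC(=O)C=C(C)C)C(=C)C(OCC)OC(C=C)c1cc(O[Si](C)(C)C(C)(C)C)ccc1O[Si](C)(C)C(C)(C)C | intermediate
14 | (1S)-1-{5-[2,5-bis(tert-butyldimethylsilyloxy)phenyl]-2-ethoxy-2,5-dihydrofuran-3-yl}-4-methylpent-3-enyl 3-methylbut-2-enoate (mixture at ring C2 and C5) | CC(C)=CC[C@H](OC(=O)C=C(C)C)C1=CC(c2cc(O[Si](C)(C)C(C)(C)C)ccc2O[Si](C)(C)C(C)(C)C)OC1OCC | intermediate
15 | (1S)-1-{5-[2,5-bis(tert-butyldimethylsilyloxy)phenyl]furan-3-yl}-4-methylpent-3-enyl 3-methylbut-2-enoate | CC(C)=CC[C@H](OC(=O)C=C(C)C)c1coc(-c2cc(O[Si](C)(C)C(C)(C)C)ccc2O[Si](C)(C)C(C)(C)C)c1 | intermediate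
16 | (1S)-1-[5-(2,5-dihydroxyphenyl)furan-3-yl]-4-methylpent-3-enyl 3-methylbut-2-enoate | CC(C)=CC[C@H](OC(=O)C=C(C)C)c1coc(-c2cc(O)ccc2O)c1 | target

**Step count**

Total: 10 steps. Longest linear sequence: 8 steps (steps 1, 2, 3, 4, 7, 8, 9, 10); the aryl branch (steps 5, 6) joins at step 7.

**Steps most likely to fail**

Step 7 (acetal exchange). The alcohol may add to the terminal methylene carbon of the allylic collidinium salt with allylic transposition to an enol ether. The neighbouring ester carbonyl may capture the oxocarbenium ion, or residual silyl triflate may silylate the carbinol faster than the salt is intercepted. The fallback sets out from 8. Acetyl chloride with catalytic ZnBr2 in CH2Cl2 should exchange one ethoxy group for chloride and give the α-chloro ether (3S)-2-[chloro(ethoxy)methyl]-6-methylhepta-1,5-dien-3-yl 3-methylbut-2-enoate F1. F1 is then used to O-alkylate 11 in the presence of iPr2NEt in CH2Cl2 at 0 °C, the classical α-halo ether route to mixed acetals, and the route is rejoined at 13.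

Step 3 (kinetic resolution). Epoxidation of the hindered, inductively deactivated 1,1-disubstituted olefin may be so slow that the rate difference between the enantiomers erodes. Hydroxyl-directed epoxidation of the trisubstituted olefin may compete, and alkoxide exchange at the acetal on titanium is possible. The fallback sets out from 5. Dess–Martin oxidation should give the enone 2-(diethoxymethyl)-6-methylhepta-1,5-dien-3-one F2. Corey–Bakshi–Shibata reduction of F2 with (R)-2-methyl-CBS-oxazaborolidine and BH3·SMe2 in THF at low temperature, in which the α-branched alkenyl group acts as the large substituent, should deliver the (S)-alcohol and rejoin the route at 6 while using all of the material.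

Step 8 (ring-closing metathesis). Closure onto the congested 1,1-disubstituted olefin may be slower than decay of the ruthenium methylidene. The ruthenium hydrides so formed can move the double bond of the allylic ether into conjugation, and dimerization through the vinyl group can take over. The fallback sets out from 10 and redesigns the diene so that no methylidene is formed. Addition of prop-1-enylmagnesium bromide in THF at −78 °C should give 1-[2,5-bis(tert-butyldimethylsilyloxy)phenyl]but-2-en-1-ol F3. F3 is coupled with 8 by the protocol of step 7 (through 12) to the methyl-capped diene acetal (3S)-2-[{1-[2,5-bis(tert-butyldimethylsilyloxy)phenyl]but-2-enyloxy}(ethoxy)methyl]-6-methylhepta-1,5-dien-3-yl 3-methylbut-2-enoate F4. Ring-closing metathesis of F4 with the same second-generation Grubbs catalyst then expels propene and propagates through the longer-lived ruthenium ethylidene, and the route is rejoined at 14.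

**Further compounds**

F1 | step 7 | (3S)-2-[chloro(ethoxy)methyl]-6-methylhepta-1,5-dien-3-yl 3-methylbut-2-enoate (mixture at the chloro ether carbon) | CC(C)=CC[C@H](OC(=O)C=C(C)C)C(=C)C(Cl)OCC
F2 | step 3 | 2-(diethoxymethyl)-6-methylhepta-1,5-dien-3-one | CC(C)=CCC(=O)C(=C)C(OCC)OCC
F3 | step 8 | 1-[2,5-bis(tert-butyldimethylsilyloxy)phenyl]but-2-en-1-ol (racemic, E/Z mixture) | CC=CC(O)c1cc(O[Si](C)(C)C(C)(C)C)ccc1O[Si](C)(C)C(C)(C)C
F4 | step 8 | (3S)-2-[{1-[2,5-bis(tert-butyldimethylsilyloxy)phenyl]but-2-enyloxy}(ethoxy)methyl]-6-methylhepta-1,5-dien-3-yl 3-methylbut-2-enoate (mixture at the acetal and benzylic carbons, E/Z mixture) | CC(C)=CC[C@H](OC(=O)C=C(C)C)C(=C)C(OCC)OC(C=CC)c1cc(O[Si](C)(C)C(C)(C)C)ccc1O[Si](C)(C)C(C)(C)C
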